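## The problem

The target, (2S,4aS,5R,6R,8aS)-1,1,4a,6-tetramethyl-5-[(3E,7E)-4,8,12-trimethyltrideca-3,7,11-trien-1-yl]decahydronaphthalene-2,6-diol (26), is a cis-fused decalin: in triterpenoid numbering 3S,5S,8R,9R,10S, with C5–H and the C10 methyl on the same (β) face. A cis fusion rules out a cationic polyene cyclisation, which would give the trans ring junction. Three contiguous congested carbons (C4 quaternary, C5, C10 quaternary) form the fusion, and C9, which carries the homofarnesyl chain, sits between quaternary C10 and the tertiary carbinol C8. C10 and C5 have to be set together and in absolute terms. Once the cis-decalin exists, its convex β face should steer a carbon nucleophile to C9 (chain β), and that chain should then send oxygen to the α face of C8. C3 is insulated from the other centres by the C4 gem-dimethyl group and needs reagent control. The chain holds three trisubstituted alkenes, so once it is attached, strong acid, electrophilic oxidants, halonium reagents, hydroboration and hydrogenation are excluded. The C8 tertiary alcohol can dehydrate, and C5 can epimerise while C6 is a carbonyl. The enabling feature is ring A: oxygen at C3 next to C4(CH3)2, joined to ring B through C5 (H) and C10 (CH3). Cutting C1–C10 and C4–C5 gives a 2-silyloxydiene (C1=C2–C3(O)=C4Me2) and a C5=C10 double bond which, with carbonyls at C6 and C9, is one methyl-bearing C=C of 2,6-dimethyl-1,4-benzoquinone; its second methyl is the C8 methyl.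

## Retrosynthesis

**C3 carbinol.** Target 26 is cut back to ketone 25 (C3–H bond). Doing this last keeps C3 masked, without a protecting-group step, as the silyl enol ether that the cycloaddition delivers (24). The forward step needs hydride delivery to the α face of a ketone flanked by a quaternary carbon and a methylene, with the chain alkenes untouched.

**C7 oxygen.** 24 is traced to the α-silyloxy ketone 21 through alcohol 22 and thiocarbonate 23. The C7 carbonyl is only an activating group; a hydrazone-based removal would risk expelling the α-oxygen, so reduction and radical deoxygenation are used. This needs the C8 oxygen capped, which is done in the pot that creates it.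

**C9–C11 and C8–O.** 21 is cut at both bonds to enone 12 and homofarnesyl bromide 16 (via Grignard reagent 17 and silyl enol ether 18). Opening an 8,9-epoxide at neopentyl C9 is sterically unrealistic, and hydrating a ring alkene after the chain is on cannot be chemoselective. Enolate oxidation is the one C8 oxygenation that ignores the chain alkenes. The forward reaction needs conjugate addition at a β-carbon next to quaternary C10 from the β face, then hydroxylation from the α face.

**Chain.** 16 comes from homofarnesol 15, and 15 from commercial (2E,6E)-farnesyl bromide 13 by a one-carbon homologation that keeps both E alkenes.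

**Carbonyl transposition.** Enone 12 (C7 carbonyl, C8=C9) is traced through allylic alcohol 11 and epoxy ketone 9 to enone 8 (C9 carbonyl, C7=C8). This moves the oxygen from C9, where the quinone puts it, to C7, where the conjugate addition needs it.

**C6 oxygen.** 8 is traced through acetate 6 and alcohol 5 to enedione 4. The C6 carbonyl exists only because the dienophile is a quinone. Reducing it first also removes the enolisable position next to C5.

**Ring A (key cut).** 4 is cut at C1–C10 and C4–C5 to diene 2 and quinone 3. A [4+2] gives the cis fusion directly and sets the quaternary C10, the C4 gem-dimethyl group and the C3 oxygen in one step from two achiral C8/C15 pieces. The forward reaction needs one enantioface of the quinone C=C and the orientation that joins CMe2 to the unsubstituted carbon.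

**Diene.** 2 is the silyl enol ether of commercial 4-methylpent-1-en-3-one 1; only one enolisation is possible.

## Roads not taken

Alternative 1: Here ring A is closed by an anionic oxy-Cope rearrangement. Mesitol A1 would be dearomatised by ortho C-methylation, bridged by a [4+2] with an ethylene equivalent and vinylated to the bicyclic carbinol A2. Its potassium alkoxide (KH, 18-crown-6) would undergo the [3,3] shift that breaks C3–C8 and forms C1–C10, giving the cis-octalinone A3. The merits are real: the regiochemistry is unambiguous, the bridged transition state enforces the cis fusion, and A3 carries no surplus oxygen. One allylic oxidation at C7 would give the C3-keto analogue of enone 12 in roughly half the steps the chosen route needs to reach 12. The weak points are the absolute configuration (A2 comes from achiral A1 by a cycloaddition with no established catalytic asymmetric version, so a resolution or auxiliary is needed) and the free C3 ketone, which must be protected or reduced before any organometallic step. On step economy and on security of the key step this road is better. The chosen plan sets against it absolute stereocontrol by catalysis in the ring-forming step and a C3 ketone that arrives already masked.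

Alternative 2: Here the C4–C5 bond is cut. Cp2TiCl (trivalent titanium) would open the S epoxide of enone A4 to the C4 tertiary radical, which adds 6-exo to C5; protonation of the titanium enolate gives hydroxy ketone A5. Its merit is that C3 is set before ring closure by a reagent-controlled epoxidation, which removes the uncertainty of step 17 here, and the C7 ketone is already in place. Its weak points are that the quaternary C10 centre of A4 must be made enantiopure independently of the epoxide, and that the C8 methyl and the C8=C9 unsaturation are missing (regioselective methylation at C8 against C6, then dehydrogenation). The tertiary radical must also bond to a β-carbon next to a quaternary centre, in competition with reduction or elimination of the radical. It is better at C3 and worse at C10 and C8; overall it should need at least as many steps to reach an enone like 12.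

Alternative 3: Here ring B is made by a [4+2]. The aminosilyloxydiene A6 (C5 to C8 with the C8 methyl) would add to the C9=C10 bond of tetraenal A7 under a chiral Lewis acid, forming C5–C10 and C8–C9; acid then gives the formyl enone A8. Its merit is exactly where the chosen plan is weakest: the C9–C11 bond and the whole chain are present from the start, and the C9/C10 relationship follows from the E geometry of the enal. Its weak points are that a β-alkyl α-methyl enal is a sluggish dienophile, and that ring A (C1 to C4, the gem-dimethyl group, the C4–C5 bond with cis fusion, C3) must then be built over many steps with the acid-sensitive polyene on board. The chosen plan builds ring A with all three features in one step and carries the chain through only the last seven steps.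

Key step: step 2

Convention: bicyclic compounds are named on a decalin stem with triterpenoid locants C1–C10 (chain from C11); β is the face of the C10 methyl, α the opposite face; "homofarnesyl" is (3E,7E)-4,8,12-trimethyltrideca-3,7,11-trien-1-yl.

Assumption: the (R)-configured oxazaborolidinium catalyst is written in step 2 because the usual binding picture (boron on the C6 oxygen, C5–H contact to the ring oxygen, aryl group under C5=C10) exposes the needed α face for that antipode; if this diene reacts through another complex, the (S)-catalyst is used instead.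

## Route

Step 1
Reactants: 1 4-methylpent-1-en-3-one
Product: 2 4-methyl-3-(triisopropylsilyloxy)penta-1,3-diene
Conditions: i-Pr3SiOTf, Et3N, Et2O, 0 °C to rt
Reagents that add atoms: triisopropylsilyl trifluoromethanesulfonate, CC(C)[Si](C(C)C)(C(C)C)OS(=O)(=O)C(F)(F)F
Why: Silyl enol ether formation by soft enolisation (silyl triflate and amine); the isopropyl methine is the only enolisable position, so a single tetrasubstituted enol ether forms with no E/Z question.

Step 2
Reactants: 2 4-methyl-3-(triisopropylsilyloxy)penta-1,3-diene; 3 2,6-dimethyl-1,4-benzoquinone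
Product: 4 4,4,8,10β-tetramethyl-3-(triisopropylsilyloxy)-5β-H-decalin-2,7-diene-6,9-dione
Conditions: (R)-1-(2-methylphenyl)-3,3-diphenyltetrahydro-1H,3H-pyrrolo[1,2-c][1,3,2]oxazaborole (20 mol %), HN(SO2CF3)2 (20 mol %), excess 2, CH2Cl2, −78 to −40 °C; cold filtration through neutral alumina
Reagents that add atoms: none
Why: Diels–Alder reaction of a 2-silyloxydiene with a benzoquinone under a chiral oxazaborolidinium Lewis acid; the closest known case is the same catalyst with 2-(triisopropylsilyloxy)buta-1,3-diene and methyl-substituted benzoquinones. The cation should bind the more basic, less hindered C6 carbonyl (C–H on both flanks), placing the C5=C10 bond over an aryl group so that the diene adds endo to the open face. Ring A closes as a six-membered carbocycle by [4+2] addition (concerted but asynchronous, or as two successive Michael-type bond formations), forming C1–C10 and C4–C5 and leaving the C2=C3 silyl enol ether. C10 and C5 are created together: their cis relation follows from addition of both termini to one face of the ring alkene, and their absolute configuration from the face the catalyst leaves open. The orientation needed (CH2 to the methyl-bearing C10, CMe2 to C5) is the one that keeps the two fully substituted carbons apart, and it is also the intrinsic orientation of the uncatalysed reaction because C5 is β to the C9 carbonyl. The usual catalyst rule would send the nucleophilic terminus to C10, which here would join CMe2 to C(CH3) and should be far slower. A fully substituted nucleophilic terminus is outside the reported scope, so rate and enantioselectivity are not secured by precedent; the triflimide-activated catalyst, low temperature and excess diene are chosen for that reason. The adduct is reduced at once (step 3) so that C5–H next to the C6 carbonyl cannot epimerise.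

Step 3
Reactants: 4 4,4,8,10β-tetramethyl-3-(triisopropylsilyloxy)-5β-H-decalin-2,7-diene-6,9-dione
Product: 5 6α-hydroxy-4,4,8,10β-tetramethyl-3-(triisopropylsilyloxy)-5β-H-decalin-2,7-dien-9-one
Conditions: NaBH4, CeCl3·7H2O, MeOH, −78 °C
Reagents that add atoms: none
Why: Luche 1,2-reduction; the C6 carbonyl is far more accessible than the C9 carbonyl (between quaternary C10 and methyl-bearing C8), and hydride should enter from the convex β face (the C6 configuration is removed in step 5). With C6 sp3, C5 is no longer enolisable.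

Step 4
Reactants: 5 6α-hydroxy-4,4,8,10β-tetramethyl-3-(triisopropylsilyloxy)-5β-H-decalin-2,7-dien-9-one
Product: 6 6α-acetoxy-4,4,8,10β-tetramethyl-3-(triisopropylsilyloxy)-5β-H-decalin-2,7-dien-9-one
Conditions: Ac2O, pyridine, DMAP (cat.), CH2Cl2, 0 °C to rt
Reagents that add atoms: acetic anhydride, CC(=O)OC(C)=O
Why: DMAP-catalysed acetylation of a secondary allylic alcohol; it turns the C6 oxygen into a leaving group γ to the C9 carbonyl.

Step 5
Reactants: 6 6α-acetoxy-4,4,8,10β-tetramethyl-3-(triisopropylsilyloxy)-5β-H-decalin-2,7-dien-9-one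
Product: 8 4,4,8,10β-tetramethyl-3-(triisopropylsilyloxy)-5β-H-decalin-2,7-dien-9-one, via deconjugated Δ6 ketone 7 (not isolated)
Conditions: SmI2 (2.5 equiv), THF–MeOH, −78 °C; then DBU, CH2Cl2, rt
Reagents that add atoms: none
Why: Reductive cleavage of a γ-acyloxy enone by divalent samarium (vinylogous α-ketol reduction): the ketyl expels acetate, the dienolate is protonated mainly at C8 to give 7, and DBU returns the double bond to conjugation.

Step 6
Reactants: 8 4,4,8,10β-tetramethyl-3-(triisopropylsilyloxy)-5β-H-decalin-2,7-dien-9-one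
Product: 9 7β,8β-epoxy-4,4,8α,10β-tetramethyl-3-(triisopropylsilyloxy)-5β-H-decalin-2-en-9-one
Conditions: t-BuOOH, DBU, CH2Cl2, 0 °C to rt
Reagents that add atoms: tert-butyl hydroperoxide, CC(C)(C)OO
Why: Weitz–Scheffer nucleophilic epoxidation of an α-methyl enone; the peroxide anion adds to unhindered C7 from the convex β face and does not touch the electron-rich silyl enol ether (the epoxide configuration is lost in step 8).

Step 7
Reactants: 9 7β,8β-epoxy-4,4,8α,10β-tetramethyl-3-(triisopropylsilyloxy)-5β-H-decalin-2-en-9-one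
Product: 11 7β-hydroxy-4,4,8,10β-tetramethyl-3-(triisopropylsilyloxy)-5β-H-decalin-2,8-diene, via epoxy hydrazone 10 (not isolated)
Conditions: N2H4·H2O, AcOH (cat.), MeOH, 0 °C to rt
Reagents that add atoms: none
Why: Wharton transposition: the hydrazone loses N2 as the epoxide opens, moving the double bond to C8=C9 and leaving the C7 hydroxyl.

Step 8
Reactants: 11 7β-hydroxy-4,4,8,10β-tetramethyl-3-(triisopropylsilyloxy)-5β-H-decalin-2,8-diene
Product: 12 4,4,8,10β-tetramethyl-3-(triisopropylsilyloxy)-5β-H-decalin-2,8-dien-7-one
Conditions: MnO2, CH2Cl2, rt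
Reagents that add atoms: none
Why: MnO2 oxidation of an allylic alcohol; the enone now has its carbonyl at C7 and its β-carbon at C9.

Step 9
Reactants: 13 (2E,6E)-farnesyl bromide
Product: 15 (3E,7E)-homofarnesol, via homofarnesyl(isopropoxy)dimethylsilane 14 (not isolated)
Conditions: (i-PrO)Me2SiCH2MgCl (from the chloride and Mg), Li2CuCl4 (5 mol %), THF, −20 to 0 °C; then KF, KHCO3, H2O2 (30 %), THF–MeOH, rt
Reagents that add atoms: (isopropoxydimethylsilyl)methylmagnesium chloride, CC(C)O[Si](C)(C)C[Mg]Cl; hydrogen peroxide, OO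
Why: Copper-catalysed coupling of a primary allylic bromide with a silylmethyl Grignard reagent at the α carbon with retention of alkene geometry, then Tamao oxidation of C–Si to C–OH; buffered peroxide/fluoride does not epoxidise trisubstituted alkenes.

Step 10
Reactants: 15 (3E,7E)-homofarnesol
Product: 16 (3E,7E)-homofarnesyl bromide
Conditions: CBr4, PPh3, CH2Cl2, 0 °C
Reagents that add atoms: carbon tetrabromide, BrC(Br)(Br)Br
Why: Appel bromination of a primary alcohol under neutral conditions, which leaves the homoallylic alkene geometry intact.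

Step 11
Reactants: 12 4,4,8,10β-tetramethyl-3-(triisopropylsilyloxy)-5β-H-decalin-2,8-dien-7-one; 16 (3E,7E)-homofarnesyl bromide
Product: 18 9β-homofarnesyl-4,4,8,10β-tetramethyl-3-(triisopropylsilyloxy)-7-(trimethylsilyloxy)-5β-H-decalin-2,7-diene, via homofarnesylmagnesium bromide 17 (not isolated)
Conditions: 16, Mg, THF; then CuBr·SMe2 (10 mol %), HMPA, Me3SiCl, 12, THF, −78 to −40 °C; Et3N, pentane work-up
Reagents that add atoms: chlorotrimethylsilane, C[Si](C)(C)Cl
Why: Copper-catalysed conjugate addition of a Grignard reagent accelerated by Me3SiCl/HMPA, with the enolate trapped as its silyl enol ether. C9 should be attacked axially from the β face, anti to ring carbon C1, on the half-chair that keeps C4 equatorial on ring B, since the α face is blocked by ring A; this puts the chain β, cis to the C10 methyl.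

Step 12
Reactants: 18 9β-homofarnesyl-4,4,8,10β-tetramethyl-3-(triisopropylsilyloxy)-7-(trimethylsilyloxy)-5β-H-decalin-2,7-diene
Product: 21 9β-homofarnesyl-4,4,8β,10β-tetramethyl-8α-(triethylsilyloxy)-3-(triisopropylsilyloxy)-5β-H-decalin-2-en-7-one, via lithium enolate 19 (not isolated), via lithium 8α-alkoxide 20 (not isolated)
Conditions: MeLi, THF, 0 °C to rt; 2-(phenylsulfonyl)-3-phenyloxaziridine, −78 °C; then Et3SiOTf, 2,6-lutidine, −78 to 0 °C
Reagents that add atoms: 2-(phenylsulfonyl)-3-phenyloxaziridine, O=S(=O)(c1ccccc1)N1OC1c1ccccc1; triethylsilyl trifluoromethanesulfonate, CC[Si](CC)(CC)OS(=O)(=O)C(F)(F)F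
Why: MeLi cleaves the trimethylsilyl (not the triisopropylsilyl) enol ether to the lithium enolate, which is hydroxylated by the N-sulfonyloxaziridine, an oxidant that ignores the chain alkenes. Oxygen should arrive anti to the adjacent β chain and away from the C10 methyl, giving 8α-O/8β-CH3; the alkoxide is silylated in the same pot so that it cannot form a cyclic thiocarbonate in step 14.

Step 13
Reactants: 21 9β-homofarnesyl-4,4,8β,10β-tetramethyl-8α-(triethylsilyloxy)-3-(triisopropylsilyloxy)-5β-H-decalin-2-en-7-one
Product: 22 9β-homofarnesyl-7β-hydroxy-4,4,8β,10β-tetramethyl-8α-(triethylsilyloxy)-3-(triisopropylsilyloxy)-5β-H-decalin-2-ene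
Conditions: i-Bu2AlH, CH2Cl2, −78 °C; Rochelle salt work-up
Reagents that add atoms: none
Why: Hydride reduction of a hindered ketone at low temperature through an aluminium alkoxide, which should avoid silyl migration between the vicinal oxygens; the C7 configuration (drawn β) is irrelevant because C7 becomes CH2.

Step 14
Reactants: 22 9β-homofarnesyl-7β-hydroxy-4,4,8β,10β-tetramethyl-8α-(triethylsilyloxy)-3-(triisopropylsilyloxy)-5β-H-decalin-2-ene
Product: 23 O-(7β-yl) imidazole-1-carbothioate of 22
Conditions: 1,1'-thiocarbonyldiimidazole, DMAP, ClCH2CH2Cl, 60 °C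
Reagents that add atoms: 1,1'-thiocarbonyldiimidazole, S=C(n1cncc1)n1cncc1
Why: Thioacylation of the secondary alcohol under neutral conditions, the first half of a Barton–McCombie deoxygenation.

Step 15
Reactants: 23 O-(7β-yl) imidazole-1-carbothioate of 22
Product: 24 9β-homofarnesyl-4,4,8β,10β-tetramethyl-8α-(triethylsilyloxy)-3-(triisopropylsilyloxy)-5β-H-decalin-2-ene
Conditions: Bu3SnH (0.2 M), AIBN, toluene, 100 °C
Reagents that add atoms: none
Why: Barton–McCombie deoxygenation; at this stannane concentration hydrogen transfer to the C7 radical should outrun 6-exo closure onto the C13=C14 alkene, and a β-silyloxy radical does not fragment.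

Step 16
Reactants: 24 9β-homofarnesyl-4,4,8β,10β-tetramethyl-8α-(triethylsilyloxy)-3-(triisopropylsilyloxy)-5β-H-decalin-2-ene
Product: 25 9β-homofarnesyl-8α-hydroxy-4,4,8β,10β-tetramethyl-5β-H-decalin-3-one
Conditions: Bu4NF, AcOH, THF, 0 °C to rt
Reagents that add atoms: none
Why: Buffered fluoride desilylation releases the C3 ketone from the silyl enol ether and the C8 tertiary alcohol from its silyl ether, without acid that could ionise the alcohol or the polyene.

Step 17
Reactants: 25 9β-homofarnesyl-8α-hydroxy-4,4,8β,10β-tetramethyl-5β-H-decalin-3-one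
Product: 26 9β-homofarnesyl-4,4,8β,10β-tetramethyl-5β-H-decalin-3β,8α-diol (target)
Conditions: (R)-1-methyl-3,3-diphenyltetrahydro-1H,3H-pyrrolo[1,2-c][1,3,2]oxazaborole ((R)-Me-CBS, 20 mol %), catecholborane, toluene, −78 to −40 °C; aqueous NaOH work-up
Reagents that add atoms: none
Why: CBS reduction, in which the catalyst distinguishes the quaternary C4 flank from the C2 methylene; the (R)-catalyst should deliver hydride to the α face and give the 3S (3β) alcohol. Catecholborane does not hydroborate the chain alkenes at this temperature.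

## Compound list

1 | 4-methylpent-1-en-3-one | C=CC(=O)C(C)C | starting material
2 | 4-methyl-3-(triisopropylsilyloxy)penta-1,3-diene | C=CC(O[Si](C(C)C)(C(C)C)C(C)C)=C(C)C | intermediate
3 | 2,6-dimethyl-1,4-benzoquinone | CC1=CC(=O)C=C(C)C1=O | starting material
4 | (4aR,8aS)-2,5,5,8a-tetramethyl-6-(triisopropylsilyloxy)-4a,5,8,8a-tetrahydronaphthalene-1,4-dione (cis enedione; 5β-H, 10β-CH3) | O=C1[C@@]2(C)CC=C(O[Si](C(C)C)(C(C)C)C(C)C)C(C)(C)[C@H]2C(=O)C=C1C | intermediate
5 | 6α-hydroxy-4,4,8,10β-tetramethyl-3-(triisopropylsilyloxy)-5β-H-decalin-2,7-dien-9-one | O=C1[C@@]2(C)CC=C(O[Si](C(C)C)(C(C)C)C(C)C)C(C)(C)[C@H]2[C@@H](O)C=C1C | intermediate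
6 | 6α-acetoxy-4,4,8,10β-tetramethyl-3-(triisopropylsilyloxy)-5β-H-decalin-2,7-dien-9-one | O=C1[C@@]2(C)CC=C(O[Si](C(C)C)(C(C)C)C(C)C)C(C)(C)[C@H]2[C@@H](OC(C)=O)C=C1C | intermediate
7 | 4,4,8α,10β-tetramethyl-3-(triisopropylsilyloxy)-5β,8β-H-decalin-2,6-dien-9-one | O=C1[C@@]2(C)CC=C(O[Si](C(C)C)(C(C)C)C(C)C)C(C)(C)[C@H]2C=C[C@H]1C | intermediate (not isolated)
8 | 4,4,8,10β-tetramethyl-3-(triisopropylsilyloxy)-5β-H-decalin-2,7-dien-9-one | O=C1[C@@]2(C)CC=C(O[Si](C(C)C)(C(C)C)C(C)C)C(C)(C)[C@H]2CC=C1C | intermediate
9 | 7β,8β-epoxy-4,4,8α,10β-tetramethyl-3-(triisopropylsilyloxy)-5β-H-decalin-2-en-9-one | O=C1[C@@]2(C)CC=C(O[Si](C(C)C)(C(C)C)C(C)C)C(C)(C)[C@H]2C[C@@H]3O[C@]13C | intermediate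
10 | 9-hydrazone of 9 | NN=C1[C@@]2(C)CC=C(O[Si](C(C)C)(C(C)C)C(C)C)C(C)(C)[C@H]2C[C@@H]3O[C@]13C | intermediate (not isolated)
11 | 7β-hydroxy-4,4,8,10β-tetramethyl-3-(triisopropylsilyloxy)-5β-H-decalin-2,8-diene | CC1=C[C@@]2(C)CC=C(O[Si](C(C)C)(C(C)C)C(C)C)C(C)(C)[C@H]2C[C@@H]1O | intermediate
12 | 4,4,8,10β-tetramethyl-3-(triisopropylsilyloxy)-5β-H-decalin-2,8-dien-7-one | CC1=C[C@@]2(C)CC=C(O[Si](C(C)C)(C(C)C)C(C)C)C(C)(C)[C@H]2CC1=O | intermediate
13 | (2E,6E)-farnesyl bromide, (2E,6E)-1-bromo-3,7,11-trimethyldodeca-2,6,10-triene | CC(C)=CCC/C(C)=C/CC/C(C)=C/CBr | starting material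
14 | [(3E,7E)-4,8,12-trimethyltrideca-3,7,11-trien-1-yl](isopropoxy)dimethylsilane | CC(C)=CCC/C(C)=C/CC/C(C)=C/CC[Si](C)(C)OC(C)C | intermediate (not isolated)
15 | (3E,7E)-homofarnesol, (3E,7E)-4,8,12-trimethyltrideca-3,7,11-trien-1-ol | CC(C)=CCC/C(C)=C/CC/C(C)=C/CCO | intermediate
16 | (3E,7E)-homofarnesyl bromide, (3E,7E)-1-bromo-4,8,12-trimethyltrideca-3,7,11-triene | CC(C)=CCC/C(C)=C/CC/C(C)=C/CCBr | intermediate
17 | (3E,7E)-homofarnesylmagnesium bromide | CC(C)=CCC/C(C)=C/CC/C(C)=C/CC[Mg]Br | intermediate (not isolated)
18 | 9β-homofarnesyl-4,4,8,10β-tetramethyl-3-(triisopropylsilyloxy)-7-(trimethylsilyloxy)-5β-H-decalin-2,7-diene | CC(C)=CCC/C(C)=C/CC/C(C)=C/CC[C@@H]1[C@@]2(C)CC=C(O[Si](C(C)C)(C(C)C)C(C)C)C(C)(C)[C@H]2CC(O[Si](C)(C)C)=C1C | intermediate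
19 | lithium C7 enolate from 18 | CC(C)=CCC/C(C)=C/CC/C(C)=C/CC[C@@H]1[C@@]2(C)CC=C(O[Si](C(C)C)(C(C)C)C(C)C)C(C)(C)[C@H]2CC(O[Li])=C1C | intermediate (not isolated)
20 | lithium 8α-alkoxide of 9β-homofarnesyl-8α-hydroxy-4,4,8β,10β-tetramethyl-3-(triisopropylsilyloxy)-5β-H-decalin-2-en-7-one | CC(C)=CCC/C(C)=C/CC/C(C)=C/CC[C@@H]1[C@@]2(C)CC=C(O[Si](C(C)C)(C(C)C)C(C)C)C(C)(C)[C@H]2CC(=O)[C@@]1(C)O[Li] | intermediate (not isolated)
21 | 9β-homofarnesyl-4,4,8β,10β-tetramethyl-8α-(triethylsilyloxy)-3-(triisopropylsilyloxy)-5β-H-decalin-2-en-7-one | CC(C)=CCC/C(C)=C/CC/C(C)=C/CC[C@@H]1[C@@]2(C)CC=C(O[Si](C(C)C)(C(C)C)C(C)C)C(C)(C)[C@H]2CC(=O)[C@@]1(C)O[Si](CC)(CC)CC | intermediate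
22 | 9β-homofarnesyl-7β-hydroxy-4,4,8β,10β-tetramethyl-8α-(triethylsilyloxy)-3-(triisopropylsilyloxy)-5β-H-decalin-2-ene | CC(C)=CCC/C(C)=C/CC/C(C)=C/CC[C@@H]1[C@@]2(C)CC=C(O[Si](C(C)C)(C(C)C)C(C)C)C(C)(C)[C@H]2C[C@H](O)[C@@]1(C)O[Si](CC)(CC)CC | intermediate
23 | O-(7β-yl) imidazole-1-carbothioate of 22 | CC(C)=CCC/C(C)=C/CC/C(C)=C/CC[C@@H]1[C@@]2(C)CC=C(O[Si](C(C)C)(C(C)C)C(C)C)C(C)(C)[C@H]2C[C@H](OC(=S)n3cncc3)[C@@]1(C)O[Si](CC)(CC)CC | intermediate
24 | 9β-homofarnesyl-4,4,8β,10β-tetramethyl-8α-(triethylsilyloxy)-3-(triisopropylsilyloxy)-5β-H-decalin-2-ene | CC(C)=CCC/C(C)=C/CC/C(C)=C/CC[C@@H]1[C@@]2(C)CC=C(O[Si](C(C)C)(C(C)C)C(C)C)C(C)(C)[C@H]2CC[C@@]1(C)O[Si](CC)(CC)CC | intermediate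
25 | 9β-homofarnesyl-8α-hydroxy-4,4,8β,10β-tetramethyl-5β-H-decalin-3-one | CC(C)=CCC/C(C)=C/CC/C(C)=C/CC[C@@H]1[C@@]2(C)CCC(=O)C(C)(C)[C@H]2CC[C@@]1(C)O | intermediate
26 | (2S,4aS,5R,6R,8aS)-1,1,4a,6-tetramethyl-5-[(3E,7E)-4,8,12-trimethyltrideca-3,7,11-trien-1-yl]decahydronaphthalene-2,6-diol | CC(C)=CCC/C(C)=C/CC/C(C)=C/CC[C@@H]1[C@@]2(C)CC[C@H](O)C(C)(C)[C@H]2CC[C@@]1(C)O | target

## Step count and least certain steps

Total: 17 steps. Longest linear sequence: 15 steps (steps 1–8 and 11–17, from 4-methylpent-1-en-3-one); the two-step side branch (steps 9–10) joins at step 11.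

**Step 2 (key step).** The likeliest failure is slow cycloaddition: the fully substituted diene terminus disfavours the s-cis conformation and opposes the catalyst's normal donor–acceptor pairing. The reaction may then run through uncatalysed background or through a different catalyst–quinone complex, giving low enantioselectivity; the regiochemistry itself is sterically enforced. The fallback sets out from 2 and 3 and returns at 8. The cycloaddition is run without chiral catalyst (toluene, heat, or HN(SO2CF3)2) to give 4 together with its enantiomer F1. Luche reduction as in step 3 gives 5 with its enantiomer F2. Acylation with (S)-naproxen chloride and pyridine gives the diastereomeric esters, the ester of 5 F3 and the ester of F2 F4, separated by chromatography or crystallisation. F3 is then treated with SmI2 and DBU exactly as acetate 6 in step 5, the naproxenate serving as leaving group, and rejoins the route at 8.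

**Step 11.** The β-carbon C9 is neopentyl and the enone is α-methylated, so addition may be sluggish, with enolisation at C6 or 1,2-addition consuming the chain reagent. The fallback sets out from 12 and returns at 21; the congested bond is made with a cheap two-carbon nucleophile in large excess and the chain is attached afterwards at C12–C13. Copper-catalysed addition of vinylmagnesium bromide with Me3SiCl gives the 9β-vinyl silyl enol ether F7. Hydroxylation and in-situ silylation as in step 12 give the 9β-vinyl α-silyloxy ketone F8. Hydroboration of the vinyl group with 9-BBN gives the alkylborane F9. Suzuki coupling of F9 with (1E,5E)-1-iodo-2,6,10-trimethylundeca-1,5,9-triene F10 (PdCl2(dppf), Cs2CO3, DMF–H2O, a zerovalent palladium cycle) gives 21.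

**Step 7.** The C9 carbonyl lies between quaternary C10 and the fully substituted epoxide carbon C8, so hydrazone formation may be too slow and hydrazine may open the epoxide instead. The fallback sets out from 9 and returns at 11; it reaches the same transposed allylic alcohol by a radical path. NaBH4 reduces 9 to the epoxy alcohol F5, and 1,1'-thiocarbonyldiimidazole converts it to the imidazolylthiocarbonate F6. Bu3SnH/AIBN then generates the C9 radical, which opens the adjacent epoxide to the C8=C9 alkene and a C7 alkoxy radical that is reduced to 11.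

**Step 17.** Facial selectivity may be poor if the conformational bias of the cis-decalin opposes the catalyst, or if the free C8 hydroxyl binds boron and disturbs hydride delivery. The fallback sets out from 24 and returns at 26; it reduces C3 with a stoichiometric chiral borane while the C8 oxygen is still capped. One equivalent of Bu4NF/AcOH at −20 °C cleaves only the silyl enol ether of 24, giving the 8α-triethylsilyloxy 3-ketone F11. (−)-B-Chlorodiisopinocampheylborane, (−)-Ipc2BCl, a reagent suited to ketones with a quaternary α-carbon, reduces F11 to the 3β-alcohol F12, and Bu4NF then gives 26.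

## Further compounds

F1 | step 2 | enantiomer of 4, (4aS,8aR)-2,5,5,8a-tetramethyl-6-(triisopropylsilyloxy)-4a,5,8,8a-tetrahydronaphthalene-1,4-dione | O=C1[C@]2(C)CC=C(O[Si](C(C)C)(C(C)C)C(C)C)C(C)(C)[C@@H]2C(=O)C=C1C
F2 | step 2 | enantiomer of 5 | O=C1[C@]2(C)CC=C(O[Si](C(C)C)(C(C)C)C(C)C)C(C)(C)[C@@H]2[C@H](O)C=C1C
F3 | step 2 | (S)-2-(6-methoxynaphthalen-2-yl)propanoate ester of 5 | O=C1[C@@]2(C)CC=C(O[Si](C(C)C)(C(C)C)C(C)C)C(C)(C)[C@H]2[C@@H](OC(=O)[C@@H](C)c3ccc4cc(OC)ccc4c3)C=C1C
F4 | step 2 | (S)-2-(6-methoxynaphthalen-2-yl)propanoate ester of F2 | O=C1[C@]2(C)CC=C(O[Si](C(C)C)(C(C)C)C(C)C)C(C)(C)[C@@H]2[C@H](OC(=O)[C@@H](C)c3ccc4cc(OC)ccc4c3)C=C1C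
F5 | step 7 | 7β,8β-epoxy-9α-hydroxy-4,4,8α,10β-tetramethyl-3-(triisopropylsilyloxy)-5β-H-decalin-2-ene | O[C@H]1[C@@]2(C)CC=C(O[Si](C(C)C)(C(C)C)C(C)C)C(C)(C)[C@H]2C[C@@H]3O[C@]13C
F6 | step 7 | O-(9α-yl) imidazole-1-carbothioate of F5 | S=C(n4cncc4)O[C@H]1[C@@]2(C)CC=C(O[Si](C(C)C)(C(C)C)C(C)C)C(C)(C)[C@H]2C[C@@H]3O[C@]13C
F7 | step 11 | 4,4,8,10β-tetramethyl-3-(triisopropylsilyloxy)-7-(trimethylsilyloxy)-9β-vinyl-5β-H-decalin-2,7-diene | C=C[C@@H]1[C@@]2(C)CC=C(O[Si](C(C)C)(C(C)C)C(C)C)C(C)(C)[C@H]2CC(O[Si](C)(C)C)=C1C
F8 | step 11 | 4,4,8β,10β-tetramethyl-8α-(triethylsilyloxy)-3-(triisopropylsilyloxy)-9β-vinyl-5β-H-decalin-2-en-7-one | C=C[C@@H]1[C@@]2(C)CC=C(O[Si](C(C)C)(C(C)C)C(C)C)C(C)(C)[C@H]2CC(=O)[C@@]1(C)O[Si](CC)(CC)CC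
F9 | step 11 | B-alkyl-9-borabicyclo[3.3.1]nonane from F8 (boron on C12) | B4(CC[C@@H]1[C@@]2(C)CC=C(O[Si](C(C)C)(C(C)C)C(C)C)C(C)(C)[C@H]2CC(=O)[C@@]1(C)O[Si](CC)(CC)CC)C5CCCC4CCC5
F10 | step 11 | (1E,5E)-1-iodo-2,6,10-trimethylundeca-1,5,9-triene | I/C=C(C)/CC/C=C(C)/CCC=C(C)C
F11 | step 17 | 9β-homofarnesyl-4,4,8β,10β-tetramethyl-8α-(triethylsilyloxy)-5β-H-decalin-3-one | CC(C)=CCC/C(C)=C/CC/C(C)=C/CC[C@@H]1[C@@]2(C)CCC(=O)C(C)(C)[C@H]2CC[C@@]1(C)O[Si](CC)(CC)CC
F12 | step 17 | 9β-homofarnesyl-4,4,8β,10β-tetramethyl-8α-(triethylsilyloxy)-5β-H-decalin-3β-ol | CC(C)=CCC/C(C)=C/CC/C(C)=C/CC[C@@H]1[C@@]2(C)CC[C@H](O)C(C)(C)[C@H]2CC[C@@]1(C)O[Si](CC)(CC)CC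
A1 | alternative 1 | mesitol, 2,4,6-trimethylphenol | Cc1cc(C)c(O)c(C)c1
A2 | alternative 1 | 1,3,3,5-tetramethyl-2-vinylbicyclo[2.2.2]oct-5-en-2-ol (vinyl syn to the C5=C6 bridge) | C=C[C@]1(O)C(C)(C)[C@H]2CC[C@]1(C)C=C2C
A3 | alternative 1 | cis-fused 4,4,8,10-tetramethyl-Δ8-octalin-3-one | CC1=C[C@@]2(C)CCC(=O)C(C)(C)[C@H]2CC1
A4 | alternative 2 | 4-methyl-4-{2-[(2S)-3,3-dimethyloxiran-2-yl]ethyl}cyclohex-2-en-1-one | O=C1C=C[C@](C)(CC[C@@H]2OC2(C)C)CC1
A5 | alternative 2 | cis-fused 3-hydroxy-4,4,10-trimethyldecalin-7-one | C1C[C@@]2(C)CC[C@H](O)C(C)(C)[C@H]2CC1=O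
A6 | alternative 3 | (1E,3Z)-3-(tert-butyldimethylsilyloxy)-N,N-dimethylpenta-1,3-dien-1-amine | C/C=C(O[Si](C)(C)C(C)(C)C)/C=C/N(C)C
A7 | alternative 3 | (2E,6E,10E)-2,7,11,15-tetramethylhexadeca-2,6,10,14-tetraenal | O=C/C(C)=C/CC/C=C(C)/CC/C=C(C)/CCC=C(C)C
A8 | alternative 3 | 4-formyl-4,6-dimethyl-5-(homofarnesyl)cyclohex-2-enone | CC(C)=CCC/C(C)=C/CC/C(C)=C/CC[C@@H]1[C@](C=O)(C)C=CC(=O)[C@H]1C
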